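**Retrosynthetic overview**
- The target is a trans-3-aryl-naringenin whose 3-aryl group is ring B of genkwanin; the last bond made is O1–C2 of the chromanone (ring C').
- Enabling feature: C2 carries the 4-hydroxyphenyl ring B', so it is a para-hydroxybenzylic carbon. Two phenolic oxygens lie within reach of it: O1 on the phloroglucinol ring A' (six-membered closure) and the 4'-oxygen of flavone ring B on C3 (five-membered closure). The isomeric 2-aryl-3-aroyl-2,3-dihydrobenzofuran can therefore hand C2 from O4' to O1 through a para-quinone methide while C3 stays sp3.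
- The dihydrobenzofuran is the easier skeleton: dirhodium-carbenoid C–H insertion sets C2, epimerization sets C3 trans to it, and the temporary O4'–C2 bond masks the 4'-OH and locks C3 until the end.
- Order of ring formation: flavone ring C (polyanion acylation, cyclodehydration) → dihydrofuran ring (C–H insertion) → aryl ketone (Negishi acylation) → debenzylation → chromanone ring C' (quinone-methide relay).

Key step: step 12

Assumption: Rh2(S-PTTL)4 is taken to induce the (2R) configuration at the ether carbon, as in its insertions into 2-(benzyloxy)aryl diazoacetates; if the sense proved opposite on this substrate, Rh2(R-PTTL)4 would be used instead.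

**Step 1**
Reactants: 1 4-hydroxy-3-iodobenzoic acid
Product: 2 tert-butyldimethylsilyl 4-(tert-butyldimethylsilyloxy)-3-iodobenzoate
Conditions: TBSCl (2.3 equiv), imidazole (5 equiv), DMF, rt
Reagents that add atoms: tert-butyldimethylsilyl chloride, CC(C)(C)[Si](C)(C)Cl
Why: Imidazole-promoted silylation of both the phenol and the carboxylic acid should give the silyl ether/silyl ester needed for a neutral conversion to the acid chloride.

**Step 2**
Reactants: 2 tert-butyldimethylsilyl 4-(tert-butyldimethylsilyloxy)-3-iodobenzoate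
Product: 3 4-(tert-butyldimethylsilyloxy)-3-iodobenzoyl chloride
Conditions: (COCl)2 (1.2 equiv), DMF (cat.), CH2Cl2, 0 °C → rt
Reagents that add atoms: oxalyl chloride, ClC(=O)C(=O)Cl
Why: Silyl esters are converted into acid chlorides by the Vilsmeier-type chloroiminium reagent under neutral conditions, which should leave the aryl silyl ether intact.

**Step 3**
Reactants: 4 1-(2,6-dihydroxy-4-methoxyphenyl)ethan-1-one; 3 4-(tert-butyldimethylsilyloxy)-3-iodobenzoyl chloride
Product: 5 1-[4-(tert-butyldimethylsilyloxy)-3-iodophenyl]-3-(2,6-dihydroxy-4-methoxyphenyl)propane-1,3-dione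
Conditions: LiN(SiMe3)2 (4.2 equiv), THF, −78 → −10 °C; then 3, −78 °C → rt; 1 M HCl work-up
Reagents that add atoms: none
Why: The lithium trianion of 4 should be C-acylated at the ketone enolate carbon (crossed Claisen acylation of a polyanion), giving the 1,3-diketone directly without an O-acylation/Baker–Venkataraman detour.

**Step 4**
Reactants: 5 1-[4-(tert-butyldimethylsilyloxy)-3-iodophenyl]-3-(2,6-dihydroxy-4-methoxyphenyl)propane-1,3-dione
Product: 6 5-hydroxy-2-(4-hydroxy-3-iodophenyl)-7-methoxy-4H-chromen-4-one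
Conditions: H2SO4 (cat.), AcOH, 95 °C
Reagents that add atoms: none
Why: Acid-catalysed cyclodehydration of the ortho-hydroxyaryl 1,3-diketone (the closing stage of the Baker–Venkataraman flavone synthesis) forms ring C, and the aryl silyl ether should be solvolysed under the same conditions.

**Step 5**
Reactants: 6 5-hydroxy-2-(4-hydroxy-3-iodophenyl)-7-methoxy-4H-chromen-4-one; 7 1-(benzyloxy)-4-(chloromethyl)benzene
Product: 9 5-(benzyloxy)-2-{4-[4-(benzyloxy)benzyloxy]-3-iodophenyl}-7-methoxy-4H-chromen-4-one, via mono-ether 8 (not isolated)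
Conditions: K2CO3, 7 (1.05 equiv), DMF, rt; then BnBr (2 equiv), 70 °C
Reagents that add atoms: benzyl bromide, BrCc1ccccc1
Why: In this Williamson etherification the free 4'-OH should react at room temperature, whereas the 5-OH, chelated to the chromone carbonyl, is only benzylated on heating, so the two different groups can be installed in sequence.

**Step 6**
Reactants: 9 5-(benzyloxy)-2-{4-[4-(benzyloxy)benzyloxy]-3-iodophenyl}-7-methoxy-4H-chromen-4-one; 10 ethyl diazoacetate
Product: 11 ethyl 2-{2-[4-(benzyloxy)benzyloxy]-5-[5-(benzyloxy)-7-methoxy-4-oxo-4H-chromen-2-yl]phenyl}-2-diazoacetate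
Conditions: Pd(PPh3)4 (5 mol%), Ag2CO3 (0.5 equiv), Et3N (1.3 equiv), toluene, rt
Reagents that add atoms: none
Why: Palladium-catalysed cross-coupling of aryl iodides with diazoacetates (oxidative addition to zerovalent palladium, base-assisted C–H metalation of the diazo ester, reductive elimination) keeps the diazo group and should give the aryldiazoacetate in one step.

**Step 7**
Reactants: 11 ethyl 2-{2-[4-(benzyloxy)benzyloxy]-5-[5-(benzyloxy)-7-methoxy-4-oxo-4H-chromen-2-yl]phenyl}-2-diazoacetate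
Product: 12 ethyl (2R,3S)-5-[5-(benzyloxy)-7-methoxy-4-oxo-4H-chromen-2-yl]-2-[4-(benzyloxy)phenyl]-2,3-dihydrobenzofuran-3-carboxylate (2,3-cis)
Conditions: Rh2(S-PTTL)4 (dirhodium tetrakis[N-phthaloyl-(S)-tert-leucinate], 2 mol%), toluene/CH2Cl2, −60 °C
Reagents that add atoms: none
Why: Enantioselective intramolecular 1,5 C–H insertion of the donor/acceptor dirhodium carbenoid into the benzylic ether C–H (activated by oxygen and the 4-alkoxyphenyl ring) should close the dihydrofuran; the chiral carboxylate ligands set C2 as (R), and the concerted insertion gives the cis isomer kinetically.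

**Step 8**
Reactants: 12 ethyl (2R,3S)-5-[5-(benzyloxy)-7-methoxy-4-oxo-4H-chromen-2-yl]-2-[4-(benzyloxy)phenyl]-2,3-dihydrobenzofuran-3-carboxylate
Product: 14 (2R,3R)-5-[5-(benzyloxy)-7-methoxy-4-oxo-4H-chromen-2-yl]-2-[4-(benzyloxy)phenyl]-2,3-dihydrobenzofuran-3-carboxylic acid, via trans ethyl ester 13 (not isolated)
Conditions: NaOEt (0.2 equiv), EtOH/THF, 0 °C → rt; then LiOH, H2O, rt; 1 M HCl work-up
Reagents that add atoms: lithium hydroxide, [Li+].[OH-]
Why: Base-mediated epimerization through the ester enolate should move C3 to the thermodynamically favoured trans arrangement, (3R), while the non-acidic C2 keeps the configuration from step 7; saponification then gives the acid.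

**Step 9**
Reactants: 15 1,3,5-tris(benzyloxy)benzene
Product: 16 2-bromo-1,3,5-tris(benzyloxy)benzene
Conditions: N-bromosuccinimide (1.0 equiv), CH2Cl2, −20 → 0 °C
Reagents that add atoms: N-bromosuccinimide, O=C1CCC(=O)N1Br
Why: Electrophilic aromatic bromination of the symmetric, highly activated ring should stop at the monobromide because all three free positions are equivalent and the first bromine deactivates and shields the ring.

**Step 10**
Reactants: 14 (2R,3R)-5-[5-(benzyloxy)-7-methoxy-4-oxo-4H-chromen-2-yl]-2-[4-(benzyloxy)phenyl]-2,3-dihydrobenzofuran-3-carboxylic acid; 16 2-bromo-1,3,5-tris(benzyloxy)benzene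
Product: 20 5-(benzyloxy)-2-{(2R,3R)-2-[4-(benzyloxy)phenyl]-3-[2,4,6-tris(benzyloxy)benzoyl]-2,3-dihydrobenzofuran-5-yl}-7-methoxy-4H-chromen-4-one, via acid chloride 17 (not isolated), via aryllithium 18 (not isolated), via arylzinc chloride 19 (not isolated)
Conditions: 14, (COCl)2, DMF (cat.), CH2Cl2, 0 °C → rt, concentrate; 16, n-BuLi, THF, −78 °C, then ZnCl2, −78 → 0 °C; combine, Pd(PPh3)4 (5 mol%), THF, 0 °C → rt
Reagents that add atoms: none
Why: Negishi acylation (palladium-catalysed coupling of an acid chloride with an arylzinc halide) should form the aryl ketone without base or strong acid, so the chromone, the benzylic ether C2–O bond and the trans C2/C3 relationship are untouched.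

**Step 11**
Reactants: 20 5-(benzyloxy)-2-{(2R,3R)-2-[4-(benzyloxy)phenyl]-3-[2,4,6-tris(benzyloxy)benzoyl]-2,3-dihydrobenzofuran-5-yl}-7-methoxy-4H-chromen-4-one
Product: 21 5-hydroxy-2-[(2R,3R)-2-(4-hydroxyphenyl)-3-(2,4,6-trihydroxybenzoyl)-2,3-dihydrobenzofuran-5-yl]-7-methoxy-4H-chromen-4-one
Conditions: H2 (1 atm), 10% Pd/C, EtOAc/THF, rt
Reagents that add atoms: none
Why: Catalytic hydrogenolysis should remove the five O-benzyl groups faster than it attacks the cyclic benzylic C2–O bond or the flavone C2=C3 bond under neutral conditions at atmospheric pressure, and the reaction is stopped once debenzylation is complete.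

**Step 12**
Reactants: 21 5-hydroxy-2-[(2R,3R)-2-(4-hydroxyphenyl)-3-(2,4,6-trihydroxybenzoyl)-2,3-dihydrobenzofuran-5-yl]-7-methoxy-4H-chromen-4-one
Product: 23 (2S,3R)-5,7-dihydroxy-3-[2-hydroxy-5-(5-hydroxy-7-methoxy-4-oxo-4H-chromen-2-yl)phenyl]-2-(4-hydroxyphenyl)chroman-4-one, via para-quinone methide 22 (not isolated)
Conditions: CF3CO2H (10 mol%), (CF3)2CHOH (0.005 M), 0 °C → rt
Reagents that add atoms: none
Why: Proposed new method: under catalytic acid in a strongly ionizing, non-basic solvent the O4'–C2 bond of the dihydrobenzofuran should heterolyse because C2 is para-hydroxybenzylic, giving the (protonated) para-quinone methide 22 in which C3 is still sp3 and configurationally intact; an ortho-hydroxyl of the 2,4,6-trihydroxybenzoyl group then adds to the methide carbon (oxa-1,6-addition) to form O1–C2. The closest known reaction types are the acid-mediated ring opening and C2 epimerization of 2-(4-hydroxyphenyl)-2,3-dihydrobenzofurans through quinone methides in neolignan and resveratrol-oligomer chemistry, and intramolecular oxa-1,6-additions of phenols to para-quinone methides; the transfer of the benzylic carbon from a five-membered to a six-membered oxacycle has no direct precedent. The chromanone ring closes in the 6-exo-trig mode onto the exocyclic methide C=C, in competition with the unproductive 5-exo-trig return to the dihydrobenzofuran. C2 is set by C3 under thermodynamic control: reversible ionization should funnel both C2 epimers to the trans-2,3-diaryl chromanone with both aryl groups equatorial, so (3R) dictates (2S). The step needs six-membered over five-membered closure and capture faster than loss of H-3 from the cation, which would give the achiral α-aryl chalcone; the first is expected from the stability of the chelated 5-hydroxychroman-4-one (2',4',6'-trihydroxychalcones close completely to flavanones, and the target keeps its free 4'-OH next to C3 without reverting), the second from intramolecular capture through a six-membered transition state at low temperature in a medium without base, with high dilution suppressing intermolecular Friedel–Crafts alkylation.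

**Compound list**
1 | 4-hydroxy-3-iodobenzoic acid | OC(=O)c1ccc(O)c(I)c1 | starting material
2 | tert-butyldimethylsilyl 4-(tert-butyldimethylsilyloxy)-3-iodobenzoate | CC(C)(C)[Si](C)(C)OC(=O)c1ccc(O[Si](C)(C)C(C)(C)C)c(I)c1 | intermediate
3 | 4-(tert-butyldimethylsilyloxy)-3-iodobenzoyl chloride | CC(C)(C)[Si](C)(C)Oc1ccc(C(Cl)=O)cc1I | intermediate
4 | 1-(2,6-dihydroxy-4-methoxyphenyl)ethan-1-one | COc1cc(O)c(C(C)=O)c(O)c1 | starting material
5 | 1-[4-(tert-butyldimethylsilyloxy)-3-iodophenyl]-3-(2,6-dihydroxy-4-methoxyphenyl)propane-1,3-dione | COc1cc(O)c(C(=O)CC(=O)c2ccc(O[Si](C)(C)C(C)(C)C)c(I)c2)c(O)c1 | intermediate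
6 | 5-hydroxy-2-(4-hydroxy-3-iodophenyl)-7-methoxy-4H-chromen-4-one | COc1cc(O)c2c(=O)cc(-c3ccc(O)c(I)c3)oc2c1 | intermediate
7 | 1-(benzyloxy)-4-(chloromethyl)benzene | ClCc1ccc(OCc2ccccc2)cc1 | starting material
8 | 2-{4-[4-(benzyloxy)benzyloxy]-3-iodophenyl}-5-hydroxy-7-methoxy-4H-chromen-4-one (formed in situ) | COc1cc(O)c2c(=O)cc(-c3ccc(OCc4ccc(OCc5ccccc5)cc4)c(I)c3)oc2c1 | intermediate
9 | 5-(benzyloxy)-2-{4-[4-(benzyloxy)benzyloxy]-3-iodophenyl}-7-methoxy-4H-chromen-4-one | COc1cc(OCc2ccccc2)c2c(=O)cc(-c3ccc(OCc4ccc(OCc5ccccc5)cc4)c(I)c3)oc2c1 | intermediate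
10 | ethyl diazoacetate | CCOC(=O)C=[N+]=[N-] | starting material
11 | ethyl 2-{2-[4-(benzyloxy)benzyloxy]-5-[5-(benzyloxy)-7-methoxy-4-oxo-4H-chromen-2-yl]phenyl}-2-diazoacetate | CCOC(=O)C(=[N+]=[N-])c1cc(-c2cc(=O)c3c(OCc4ccccc4)cc(OC)cc3o2)ccc1OCc1ccc(OCc2ccccc2)cc1 | intermediate
12 | ethyl (2R,3S)-5-[5-(benzyloxy)-7-methoxy-4-oxo-4H-chromen-2-yl]-2-[4-(benzyloxy)phenyl]-2,3-dihydrobenzofuran-3-carboxylate (cis) | CCOC(=O)[C@H]1c2cc(-c3cc(=O)c4c(OCc5ccccc5)cc(OC)cc4o3)ccc2O[C@H]1c1ccc(OCc2ccccc2)cc1 | intermediate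
13 | ethyl (2R,3R)-5-[5-(benzyloxy)-7-methoxy-4-oxo-4H-chromen-2-yl]-2-[4-(benzyloxy)phenyl]-2,3-dihydrobenzofuran-3-carboxylate (trans, formed in situ) | CCOC(=O)[C@@H]1c2cc(-c3cc(=O)c4c(OCc5ccccc5)cc(OC)cc4o3)ccc2O[C@H]1c1ccc(OCc2ccccc2)cc1 | intermediate
14 | (2R,3R)-5-[5-(benzyloxy)-7-methoxy-4-oxo-4H-chromen-2-yl]-2-[4-(benzyloxy)phenyl]-2,3-dihydrobenzofuran-3-carboxylic acid | OC(=O)[C@@H]1c2cc(-c3cc(=O)c4c(OCc5ccccc5)cc(OC)cc4o3)ccc2O[C@H]1c1ccc(OCc2ccccc2)cc1 | intermediate
15 | 1,3,5-tris(benzyloxy)benzene | c1ccc(COc2cc(OCc3ccccc3)cc(OCc3ccccc3)c2)cc1 | starting material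
16 | 2-bromo-1,3,5-tris(benzyloxy)benzene | Brc1c(OCc2ccccc2)cc(OCc2ccccc2)cc1OCc1ccccc1 | intermediate
17 | (2R,3R)-5-[5-(benzyloxy)-7-methoxy-4-oxo-4H-chromen-2-yl]-2-[4-(benzyloxy)phenyl]-2,3-dihydrobenzofuran-3-carbonyl chloride (formed in situ) | ClC(=O)[C@@H]1c2cc(-c3cc(=O)c4c(OCc5ccccc5)cc(OC)cc4o3)ccc2O[C@H]1c1ccc(OCc2ccccc2)cc1 | intermediate
18 | 2,4,6-tris(benzyloxy)phenyllithium (formed in situ) | [Li]c1c(OCc2ccccc2)cc(OCc2ccccc2)cc1OCc1ccccc1 | intermediate
19 | 2,4,6-tris(benzyloxy)phenylzinc chloride (formed in situ) | Cl[Zn]c1c(OCc2ccccc2)cc(OCc2ccccc2)cc1OCc1ccccc1 | intermediate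
20 | 5-(benzyloxy)-2-{(2R,3R)-2-[4-(benzyloxy)phenyl]-3-[2,4,6-tris(benzyloxy)benzoyl]-2,3-dihydrobenzofuran-5-yl}-7-methoxy-4H-chromen-4-one | O=C(c1c(OCc2ccccc2)cc(OCc2ccccc2)cc1OCc1ccccc1)[C@@H]1c2cc(-c3cc(=O)c4c(OCc5ccccc5)cc(OC)cc4o3)ccc2O[C@H]1c1ccc(OCc2ccccc2)cc1 | intermediate
21 | 5-hydroxy-2-[(2R,3R)-2-(4-hydroxyphenyl)-3-(2,4,6-trihydroxybenzoyl)-2,3-dihydrobenzofuran-5-yl]-7-methoxy-4H-chromen-4-one | O=C(c1c(O)cc(O)cc1O)[C@@H]1c2cc(-c3cc(=O)c4c(O)cc(OC)cc4o3)ccc2O[C@H]1c1ccc(O)cc1 | intermediate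
22 | 4-{(2S)-2-[2-hydroxy-5-(5-hydroxy-7-methoxy-4-oxo-4H-chromen-2-yl)phenyl]-3-oxo-3-(2,4,6-trihydroxyphenyl)propylidene}cyclohexa-2,5-dien-1-one (formed in situ) | O=C1C=CC(=C[C@H](C(=O)c2c(O)cc(O)cc2O)c2cc(-c3cc(=O)c4c(O)cc(OC)cc4o3)ccc2O)C=C1 | intermediate
23 | (2S,3R)-5,7-dihydroxy-3-[2-hydroxy-5-(5-hydroxy-7-methoxy-4-oxo-4H-chromen-2-yl)phenyl]-2-(4-hydroxyphenyl)chroman-4-one | COc1cc(O)c2c(=O)cc(-c3ccc(O)c([C@H]4C(=O)c5c(O)cc(O)cc5O[C@@H]4c4ccc(O)cc4)c3)oc2c1 | target

**Step count**
Total steps: 12. Longest linear sequence: 11 (steps 1–8 and 10–12; step 9 is a one-step branch).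

**Steps most likely to fail**

Step 12 (Proposed new method). The ring transposition may stop short under thermodynamic control, or the benzylic cation may lose H-3 and so erode the enantiomeric purity through the achiral chalcone. The fallback replaces chirality relay by kinetically biased closure and resolution, all with known chemistry. It sets out from 21: aqueous K2CO3 in MeOH under argon should open the dihydrofuran by phenolate-driven 1,6-elimination and tautomerization to the achiral (E)-2-[2-hydroxy-5-(5-hydroxy-7-methoxy-4-oxo-4H-chromen-2-yl)phenyl]-3-(4-hydroxyphenyl)-1-(2,4,6-trihydroxyphenyl)prop-2-en-1-one F1 (E/Z mixture expected, E drawn). Acidification (AcOH, MeOH, rt) then triggers the classical chalcone-to-flavanone 6-endo oxa-Michael closure, which Baldwin's rules favour over the 5-endo return to the dihydrobenzofuran. This should give the racemic trans product, that is 23 together with (2R,3S)-5,7-dihydroxy-3-[2-hydroxy-5-(5-hydroxy-7-methoxy-4-oxo-4H-chromen-2-yl)phenyl]-2-(4-hydroxyphenyl)chroman-4-one F2. Preparative chromatography on a chiral stationary phase separates the two, and the route is rejoined at 23.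

Step 7. Enantiofacial discrimination may be poor, or the catalyst may be inhibited by the chromone carbonyl and by low solubility of the substrate at −60 °C. The fallback replaces asymmetric catalysis by classical resolution and sets out from 11. Rh2(OAc)4 (1 mol%) in CH2Cl2 at rt should give the racemic cis ester, that is 12 together with ethyl (2S,3R)-5-[5-(benzyloxy)-7-methoxy-4-oxo-4H-chromen-2-yl]-2-[4-(benzyloxy)phenyl]-2,3-dihydrobenzofuran-3-carboxylate F3. The conditions of step 8 convert the pair, through 13 and ethyl (2S,3S)-5-[5-(benzyloxy)-7-methoxy-4-oxo-4H-chromen-2-yl]-2-[4-(benzyloxy)phenyl]-2,3-dihydrobenzofuran-3-carboxylate F4, into 14 and (2S,3S)-5-[5-(benzyloxy)-7-methoxy-4-oxo-4H-chromen-2-yl]-2-[4-(benzyloxy)phenyl]-2,3-dihydrobenzofuran-3-carboxylic acid F5. Fractional crystallization with 1-phenylethylamine (used as whichever enantiomer gives the less soluble salt of the wanted acid) should furnish the 1-phenylethylammonium salt of 14 F6. Acidification with 1 M HCl returns the route to 14.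

Step 10. Transmetalation of the doubly ortho-substituted arylzinc may be slow, leaving time for decarbonylation of the acylpalladium intermediate or decomposition of the acid chloride. The fallback replaces the organometallic nucleophile by an electrophilic aromatic substitution and sets out from 14 and 15. Trifluoroacetic anhydride with catalytic 85% H3PO4 in CH2Cl2 at −20 → 0 °C should convert 14 into (2R,3R)-5-[5-(benzyloxy)-7-methoxy-4-oxo-4H-chromen-2-yl]-2-[4-(benzyloxy)phenyl]-2,3-dihydrobenzofuran-3-carboxylic trifluoroacetic anhydride F7. This mixed anhydride acylates 15 (Friedel–Crafts acylation; all three free positions of 15 are equivalent), and the route is rejoined at 20.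

**Further compounds**
F1 | step 12 | (E)-2-[2-hydroxy-5-(5-hydroxy-7-methoxy-4-oxo-4H-chromen-2-yl)phenyl]-3-(4-hydroxyphenyl)-1-(2,4,6-trihydroxyphenyl)prop-2-en-1-one | O=C(c1c(O)cc(O)cc1O)/C(=C/c1ccc(O)cc1)c1cc(-c2cc(=O)c3c(O)cc(OC)cc3o2)ccc1O
F2 | step 12 | (2R,3S)-5,7-dihydroxy-3-[2-hydroxy-5-(5-hydroxy-7-methoxy-4-oxo-4H-chromen-2-yl)phenyl]-2-(4-hydroxyphenyl)chroman-4-one | COc1cc(O)c2c(=O)cc(-c3ccc(O)c([C@@H]4C(=O)c5c(O)cc(O)cc5O[C@H]4c4ccc(O)cc4)c3)oc2c1
F3 | step 7 | ethyl (2S,3R)-5-[5-(benzyloxy)-7-methoxy-4-oxo-4H-chromen-2-yl]-2-[4-(benzyloxy)phenyl]-2,3-dihydrobenzofuran-3-carboxylate | CCOC(=O)[C@@H]1c2cc(-c3cc(=O)c4c(OCc5ccccc5)cc(OC)cc4o3)ccc2O[C@@H]1c1ccc(OCc2ccccc2)cc1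
F4 | step 7 | ethyl (2S,3S)-5-[5-(benzyloxy)-7-methoxy-4-oxo-4H-chromen-2-yl]-2-[4-(benzyloxy)phenyl]-2,3-dihydrobenzofuran-3-carboxylate | CCOC(=O)[C@H]1c2cc(-c3cc(=O)c4c(OCc5ccccc5)cc(OC)cc4o3)ccc2O[C@@H]1c1ccc(OCc2ccccc2)cc1
F5 | step 7 | (2S,3S)-5-[5-(benzyloxy)-7-methoxy-4-oxo-4H-chromen-2-yl]-2-[4-(benzyloxy)phenyl]-2,3-dihydrobenzofuran-3-carboxylic acid | OC(=O)[C@H]1c2cc(-c3cc(=O)c4c(OCc5ccccc5)cc(OC)cc4o3)ccc2O[C@@H]1c1ccc(OCc2ccccc2)cc1
F6 | step 7 | 1-phenylethylammonium (2R,3R)-5-[5-(benzyloxy)-7-methoxy-4-oxo-4H-chromen-2-yl]-2-[4-(benzyloxy)phenyl]-2,3-dihydrobenzofuran-3-carboxylate (cation drawn without its configuration) | CC([NH3+])c1ccccc1.[O-]C(=O)[C@@H]1c2cc(-c3cc(=O)c4c(OCc5ccccc5)cc(OC)cc4o3)ccc2O[C@H]1c1ccc(OCc2ccccc2)cc1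
F7 | step 10 | (2R,3R)-5-[5-(benzyloxy)-7-methoxy-4-oxo-4H-chromen-2-yl]-2-[4-(benzyloxy)phenyl]-2,3-dihydrobenzofuran-3-carboxylic trifluoroacetic anhydride | O=C(OC(=O)C(F)(F)F)[C@@H]1c2cc(-c3cc(=O)c4c(OCc5ccccc5)cc(OC)cc4o3)ccc2O[C@H]1c1ccc(OCc2ccccc2)cc1
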